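Ring A, the central benzene ring, is built last. It is a resorcinol with oxygen on C-1A and C-3A, hydrogen on C-2A and adjacent carbon substituents on C-4A (C-d), C-5A (ring CH2) and C-6A (C-b), the pattern that a vinylketene and an alkynyl ether give on union. Photolysis of a benzocycloheptenyl diazo ketone bearing an ethynyl ether on the oxygen of C-e should form the bonds from C-1A to C-2A and C-6A and from C-3A to C-4A at once, closing ring A and the second dihydrofuran. The precursor holds ring B, the seven-membered ring and four stereocentres; the dihydrofuran at C-a follows.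

Key step: step 21

Atom labels: the six carbons of ring A are called C-1A to C-6A in ring order. C-1A carries the oxygen bonded to C-a, C-2A is CH, C-3A carries the oxygen bonded to C-e, C-4A carries C-d, C-5A carries the ring CH2 and C-6A carries C-b. Ring B is the dioxygenated ring fused to the seven-membered ring. C-a = O–CH(4-oxyphenyl) next to C-b; C-b = CH joining C-a, C-6A and ring B; C-c = CH(2,4-dioxyphenyl) of the seven-membered ring; C-d = CH(3,5-dioxyphenyl); C-e = O–CH(4-oxyphenyl) next to C-d. Target: C-a S, C-b S, C-c S, C-d R, C-e R.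

Abbreviations: TBS = tert-butyldimethylsilyl; pin = pinacolato; Tf = CF3SO2; Ms = CH3SO2; TRIP acid = 3,3′-bis(2,4,6-triisopropylphenyl)-1,1′-binaphthyl-2,2′-diyl hydrogen phosphate; BA = (5R,9S)-5-[(S)-(tert-butyldimethylsilyloxy)(4-methoxyphenyl)methyl]-9-(2,4-dimethoxyphenyl)-1,3-dimethoxy-8,9-dihydro-5H-benzo[7]annulen-7-yl (C-5 = C-b, C-7 = C-5A, C-9 = C-c).

Remark 1: the diazo ketone precursor and the phenol product of the key step agree with the target at every centre. The label of C-b changes from R to S in step 21, and that of C-d from S to R in step 20, by CIP ranking only.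

Remark 2: C-a is carried as the S-configured silyl ether (anti to C-b), as the allylboration delivers it; step 23 re-sets it under thermodynamic control.

Remark 3 (design): an ethynyl ether does not survive ruthenium carbenes, boranes or acid, and a carbanion at C-4A would add to it. It is therefore carried as its 1,2-dichlorovinyl ether, C-1A is brought in as the aldehyde carbon of the right fragment, and the alkyne is unmasked only after the seven-membered ring is closed. Because a p-methoxybenzylic ethynyl ether can rearrange on warming, it is kept at or below room temperature from step 18 on. The diazo ketone is photolysed cold and without storage, because its diazo group can add to the tethered alkyne.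

**Left fragment**

Step 1
Reactants: 1 1-bromo-3,5-dimethoxybenzene
Product: 3 2-bromo-4,6-dimethoxybenzaldehyde, via aryl iminium salt 2 (not isolated)
Conditions: POCl3, DMF, 0 → 90 °C; then H2O, NaOH to pH 7
Reagents that add atoms: N,N-dimethylformamide, CN(C)C=O; water, O
Why: Vilsmeier–Haack formylation goes to the position next to bromine that is ortho and para to the two methoxy groups, the position between the methoxy groups being more hindered, and hydrolysis of the iminium salt frees the aldehyde.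

Step 2
Reactants: 3 2-bromo-4,6-dimethoxybenzaldehyde; 4 diethyl {2-[methoxy(methyl)amino]-2-oxoethyl}phosphonate
Product: 5 (E)-unsaturated Weinreb amide
Conditions: NaH, THF, 0 °C → rt
Reagents that add atoms: none
Why: Horner–Wadsworth–Emmons olefination with a stabilised phosphonate anion should give the E-alkene and leaves the aryl bromide untouched.

Step 3
Reactants: 5 (E)-unsaturated Weinreb amide; 6 (2,4-dimethoxyphenyl)boronic acid
Product: 7 (3S)-3,3-diaryl Weinreb amide
Conditions: Rh(acac)(C2H4)2 (3 mol %), (R)-BINAP (3.3 mol %), K2CO3 (0.5 equiv), 6 (3 equiv), 1,4-dioxane/H2O 10:1, 100 °C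
Reagents that add atoms: none
Why: Hayashi–Miyaura asymmetric 1,4-addition, in which the aryl–rhodium species adds across the E-alkene; the (R)-ligand is expected, by the quadrant model for acyclic E-acceptors, to deliver the aryl group to the Re face of C-3, which sets C-c as S.

Step 4
Reactants: 7 (3S)-3,3-diaryl Weinreb amide; 8 vinylboronic acid pinacol ester
Product: 9 (3S)-styrene amide
Conditions: Pd(dppf)Cl2 (5 mol %), K2CO3, 1,4-dioxane/H2O, 90 °C
Reagents that add atoms: none
Why: Suzuki–Miyaura coupling of the aryl bromide installs the carbon that becomes C-b, and the amide and C-c are inert to the carbonate base.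

Step 5
Reactants: 9 (3S)-styrene amide; 10 allylboronic acid pinacol ester
Product: 11 (E)-γ-aryl allylboronate of the left fragment
Conditions: second-generation Grubbs catalyst (5 mol %), 10 (3 equiv), CH2Cl2, 40 °C
Reagents that add atoms: none
Why: Olefin cross-metathesis of a styrene with an allylboronate should give the E-configured γ-aryl allylboronate with loss of ethene.

Step 6
Reactants: 11 (E)-γ-aryl allylboronate of the left fragment; 12 4-methoxybenzaldehyde
Product: 13 anti homoallylic alcohol (C-a S, C-b R, C-c S)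
Conditions: (S)-TRIP acid (5 mol %), 4 Å molecular sieves, toluene, −30 → 0 °C; aq. NaHCO3
Reagents that add atoms: none
Why: Chiral phosphoric acid-catalysed allylboration through a closed chair transition state, in which the E-boronate gives the anti product and the (S)-acid directs attack to the Si face of the aldehyde, so that C-a is S and C-b is R whatever the remote centre C-c.

Step 7
Reactants: 13 anti homoallylic alcohol
Product: 14 TBS ether
Conditions: TBSOTf, 2,6-lutidine, CH2Cl2, −78 → 0 °C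
Reagents that add atoms: tert-butyldimethylsilyl trifluoromethanesulfonate, CC(C)(C)[Si](C)(C)OS(=O)(=O)C(F)(F)F
Why: Silylation with the silyl triflate and a hindered pyridine base protects the hindered benzylic alcohol for the organometallic steps that follow.

Step 8
Reactants: 14 TBS ether
Product: 15 methyl ketone
Conditions: MeMgBr (3 equiv), THF, 0 °C; aq. NH4Cl
Reagents that add atoms: methylmagnesium bromide, C[Mg]Br
Why: Grignard addition to a Weinreb amide stops at the ketone because the chelated tetrahedral adduct collapses only on work-up.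

Step 9
Reactants: 15 methyl ketone
Product: 16 2-triflyloxy-1-alkene
Conditions: LiN(i-Pr)2, THF, −78 °C; PhNTf2, −78 → 0 °C; aq. NH4Cl
Reagents that add atoms: N-phenylbis(trifluoromethanesulfonimide), O=S(=O)(N(c1ccccc1)S(=O)(=O)C(F)(F)F)C(F)(F)F
Why: Kinetic deprotonation at −78 °C takes a methyl proton rather than one of the hindered methylene next to C-c, and O-triflation of that enolate gives the terminal enol triflate.

**Right fragment**

Step 10
Reactants: 17 3,5-dimethoxybenzaldehyde
Product: 18 3,5-dimethoxystyrene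
Conditions: Ph3PCH3Br, KOt-Bu, THF, 0 °C → rt
Reagents that add atoms: methyltriphenylphosphonium bromide, C[P+](c1ccccc1)(c1ccccc1)c1ccccc1.[Br-]
Why: Wittig methylenation of an aromatic aldehyde with the unstabilised ylide.

Step 11
Reactants: 18 3,5-dimethoxystyrene; 10 allylboronic acid pinacol ester
Product: 19 (E)-γ-aryl allylboronate of the right fragment
Conditions: second-generation Grubbs catalyst (3 mol %), 10 (3 equiv), CH2Cl2, 40 °C
Reagents that add atoms: none
Why: The same olefin cross-metathesis as in step 5, on an unhindered styrene.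

Step 12
Reactants: 19 (E)-γ-aryl allylboronate of the right fragment; 12 4-methoxybenzaldehyde
Product: 20 (1R,2S)-anti homoallylic alcohol (C-e R, C-d S)
Conditions: (R)-TRIP acid (5 mol %), 4 Å molecular sieves, toluene, −30 °C; aq. NaHCO3
Reagents that add atoms: none
Why: The same chiral phosphoric acid-catalysed allylboration as in step 6 with the mirror-image acid, which directs attack to the Re face of the aldehyde (C-e R), and the E-boronate fixes the anti relation (C-d S).

Step 13
Reactants: 20 (1R,2S)-anti homoallylic alcohol; 21 trichloroethylene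
Product: 22 (E)-1,2-dichlorovinyl ether
Conditions: KH (2.2 equiv), THF, 0 °C → rt
Reagents that add atoms: none
Why: The potassium alkoxide adds anti to dichloroethyne formed in the flask from trichloroethylene, giving a base-stable masked ethynyl ether that is inert to boranes, chromium reagents and ruthenium carbenes.

Step 14
Reactants: 22 (E)-1,2-dichlorovinyl ether
Product: 24 primary alcohol, via B-alkyl-9-borabicyclononane 23 (not isolated)
Conditions: 9-BBN (0.5 M in THF), 0 °C → rt; then NaOH (aq), H2O2, 0 °C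
Reagents that add atoms: hydrogen peroxide, OO
Why: Hydroboration with the bulky 9-BBN takes only the terminal alkene and places boron on the terminal carbon, and alkaline peroxide oxidation gives the primary alcohol without touching C-d.

Step 15
Reactants: 24 primary alcohol
Product: 25 aldehyde (its carbonyl carbon becomes C-1A)
Conditions: Dess–Martin periodinane, NaHCO3, CH2Cl2, 0 °C → rt
Reagents that add atoms: none
Why: Buffered Dess–Martin oxidation gives the aldehyde under conditions that do not epimerise the β-centre.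

**Union and key step**

Step 16
Reactants: 16 2-triflyloxy-1-alkene; 25 aldehyde
Product: 26 allylic alcohol (both epimers at the future C-1A)
Conditions: CrCl2 (6 equiv), NiCl2 (2 mol %), DMF, rt
Reagents that add atoms: none
Why: Nozaki–Hiyama–Kishi coupling, in which the nickel-catalysed alkenylchromium species adds chemoselectively to the aldehyde and tolerates the chlorinated enol ether and the silyl ether; the new carbinol centre is removed in step 19.

Step 17
Reactants: 26 allylic alcohol
Product: 27 benzocycloheptenyl carbinol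
Conditions: second-generation Hoveyda–Grubbs catalyst (10 mol %), 1,4-benzoquinone (20 mol %), toluene (2 mM), 80 °C
Reagents that add atoms: none
Why: Ring-closing metathesis between the vinyl group on C-b and the 1,1-disubstituted alkene closes the seven-membered ring as the trisubstituted C-5A=C-6A alkene with loss of ethene, the dichlorovinyl ether being no metathesis substrate.

Step 18
Reactants: 27 benzocycloheptenyl carbinol
Product: 29 ethynyl ether carbinol, via dilithium alkoxide acetylide 28 (not isolated)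
Conditions: n-BuLi (3.5 equiv), THF, −78 → −40 °C; MeOH, −78 °C
Reagents that add atoms: none
Why: After deprotonation of the alcohol, n-BuLi eliminates HCl from the dichlorovinyl ether and exchanges the remaining chlorine for lithium, and protonation of the acetylide gives the terminal ethynyl ether at a stage where no carbonyl group is present.

Step 19
Reactants: 29 ethynyl ether carbinol
Product: 30 enone
Conditions: MnO2 (20 equiv), CH2Cl2, Et3N (1 %), rt
Reagents that add atoms: none
Why: MnO2 oxidises the allylic alcohol selectively under neutral conditions that spare the ynol ether and do not enolise toward C-b.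

Step 20
Reactants: 30 enone
Product: 32 α-diazo ketone, via trifluoroacetyl diketone 31 (not isolated)
Conditions: LiN(SiMe3)2 (1.1 equiv), THF, −78 °C; CF3CO2CH2CF3, −78 °C; aq. NH4Cl; then MsN3, Et3N, H2O, MeCN, 0 °C
Reagents that add atoms: methanesulfonyl azide, CS(=O)(=O)N=[N+]=[N-]
Why: Detrifluoroacetylative diazo transfer, in which the kinetic enolate at C-4A is C-acylated and the activated diketone takes the diazo group from the sulfonyl azide with loss of the trifluoroacetyl group; the cold, short base treatment should leave C-b intact.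

Step 21
Reactants: 32 α-diazo ketone
Product: 37 ring A phenol, via vinylketene 33 (not isolated), via cyclobutenone 34 (not isolated), via dienylketene 35 (not isolated), via cyclohexadienone 36 (not isolated)
Conditions: hν (365 nm), degassed ClCH2CH2Cl (0.005 M), 0 °C; then 80 °C in the dark
Reagents that add atoms: none
Why: Proposed new method: light expels N2 and the cycloheptenyl carbon C-5A shifts from C-1A to C-4A (Wolff rearrangement) to give vinylketene 33; the electron-rich ynol ether adds across the ketene C=C in a [2+2] step (terminal carbon C-2A to the carbonyl carbon C-1A, oxygen-bearing C-3A to C-4A) to give cyclobutenone 34, whose 4π opening to dienylketene 35 and 6π closure (C-1A to C-6A) give dienone 36 and, by tautomerisation, phenol 37. The closest known reaction is the photochemical Danheiser benzannulation of α-diazo ketones with alkoxyacetylenes, which is known only between separate partners. The dihydrofuran closes within the [2+2] step, by exo attack of C-4A on the oxygen-bearing alkyne carbon C-3A through the three-atom tether C-d–C-e–O, and ring A closes by the thermal six-electron electrocyclisation. No stereocentre is formed, and C-b to C-e are not touched because no stage is ionic or basic. The step needs C-2A to bond to C-1A, which both the tether and the polarity of the ynol ether secure, and it needs the ketene to be trapped before it dimerises, which high dilution and the tether secure.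

**Endgame**

Step 22
Reactants: 37 ring A phenol
Product: 38 phenol carbinol
Conditions: Bu4NF (1.2 equiv), THF, 0 °C; aq. NH4Cl
Reagents that add atoms: none
Why: Fluoride cleaves the silicon–oxygen bond and leaves the aryl ethers and the benzylic centres alone.

Step 23
Reactants: 38 phenol carbinol
Product: 39 octamethyl ether of the target
Conditions: TsOH·H2O (20 mol %), CH2Cl2, 0 °C
Reagents that add atoms: none
Why: Acid ionises the p-methoxybenzylic alcohol and the phenol on C-1A traps the cation in a five-membered ring closure under thermodynamic control, which places the aryl group on C-a trans to ring B on C-b and so sets C-a as S.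

Step 24
Reactants: 39 octamethyl ether of the target
Product: 40 CNP0154047.3
Conditions: BBr3 (20 equiv), CH2Cl2, −78 → 0 °C; then MeOH, H2O
Reagents that add atoms: none
Why: Lewis acid-mediated cleavage of all eight aryl methyl ethers, in which any opening of a benzylic C–O bond should revert to the trans-dihydrobenzofuran on work-up.

**Compound list**

1 | 1-bromo-3,5-dimethoxybenzene | COc1cc(Br)cc(OC)c1 | starting material
2 | N-[(2-bromo-4,6-dimethoxyphenyl)methylidene]-N-methylmethanaminium dichlorophosphate | COc1cc(Br)c(C=[N+](C)C)c(OC)c1.[O-]P(=O)(Cl)Cl | intermediate (not isolated)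
3 | 2-bromo-4,6-dimethoxybenzaldehyde | COc1cc(Br)c(C=O)c(OC)c1 | intermediate
4 | diethyl {2-[methoxy(methyl)amino]-2-oxoethyl}phosphonate | CCOP(=O)(CC(=O)N(C)OC)OCC | starting material
5 | (2E)-3-(2-bromo-4,6-dimethoxyphenyl)-N-methoxy-N-methylprop-2-enamide | CON(C)C(=O)/C=C/c1c(Br)cc(OC)cc1OC | intermediate
6 | (2,4-dimethoxyphenyl)boronic acid | COc1ccc(B(O)O)c(OC)c1 | starting material
7 | (3S)-3-(2-bromo-4,6-dimethoxyphenyl)-3-(2,4-dimethoxyphenyl)-N-methoxy-N-methylpropanamide | CON(C)C(=O)C[C@@H](c1ccc(OC)cc1OC)c1c(OC)cc(OC)cc1Br | intermediate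
8 | 2-ethenyl-4,4,5,5-tetramethyl-1,3,2-dioxaborolane | C=CB1OC(C)(C)C(C)(C)O1 | starting material
9 | (3S)-3-(2-ethenyl-4,6-dimethoxyphenyl)-3-(2,4-dimethoxyphenyl)-N-methoxy-N-methylpropanamide | CON(C)C(=O)C[C@@H](c1ccc(OC)cc1OC)c1c(OC)cc(OC)cc1C=C | intermediate
10 | 4,4,5,5-tetramethyl-2-(prop-2-en-1-yl)-1,3,2-dioxaborolane | C=CCB1OC(C)(C)C(C)(C)O1 | starting material
11 | (3S)-3-(2,4-dimethoxyphenyl)-3-{2,4-dimethoxy-6-[(1E)-3-(4,4,5,5-tetramethyl-1,3,2-dioxaborolan-2-yl)prop-1-en-1-yl]phenyl}-N-methoxy-N-methylpropanamide | CON(C)C(=O)C[C@@H](c1ccc(OC)cc1OC)c1c(OC)cc(OC)cc1/C=C/CB1OC(C)(C)C(C)(C)O1 | intermediate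
12 | 4-methoxybenzaldehyde | COc1ccc(C=O)cc1 | starting material
13 | (3S)-3-(2,4-dimethoxyphenyl)-3-{2-[(1S,2R)-1-hydroxy-1-(4-methoxyphenyl)but-3-en-2-yl]-4,6-dimethoxyphenyl}-N-methoxy-N-methylpropanamide | COc1ccc([C@@H](O)[C@@H](c2cc(OC)cc(OC)c2[C@H](c2ccc(OC)cc2OC)CC(=O)N(C)OC)C=C)cc1 | intermediate
14 | (3S)-3-{2-[(1S,2R)-1-(tert-butyldimethylsilyloxy)-1-(4-methoxyphenyl)but-3-en-2-yl]-4,6-dimethoxyphenyl}-3-(2,4-dimethoxyphenyl)-N-methoxy-N-methylpropanamide | COc1ccc([C@@H](O[Si](C)(C)C(C)(C)C)[C@@H](c2cc(OC)cc(OC)c2[C@H](c2ccc(OC)cc2OC)CC(=O)N(C)OC)C=C)cc1 | intermediate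
15 | (4S)-4-{2-[(1S,2R)-1-(tert-butyldimethylsilyloxy)-1-(4-methoxyphenyl)but-3-en-2-yl]-4,6-dimethoxyphenyl}-4-(2,4-dimethoxyphenyl)butan-2-one | COc1ccc([C@@H](O[Si](C)(C)C(C)(C)C)[C@@H](c2cc(OC)cc(OC)c2[C@H](c2ccc(OC)cc2OC)CC(C)=O)C=C)cc1 | intermediate
16 | (4S)-4-{2-[(1S,2R)-1-(tert-butyldimethylsilyloxy)-1-(4-methoxyphenyl)but-3-en-2-yl]-4,6-dimethoxyphenyl}-4-(2,4-dimethoxyphenyl)but-1-en-2-yl trifluoromethanesulfonate | COc1ccc([C@@H](O[Si](C)(C)C(C)(C)C)[C@@H](c2cc(OC)cc(OC)c2[C@H](c2ccc(OC)cc2OC)CC(=C)OS(=O)(=O)C(F)(F)F)C=C)cc1 | intermediate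
17 | 3,5-dimethoxybenzaldehyde | COc1cc(C=O)cc(OC)c1 | starting material
18 | 1-ethenyl-3,5-dimethoxybenzene | C=Cc1cc(OC)cc(OC)c1 | intermediate
19 | 2-[(2E)-3-(3,5-dimethoxyphenyl)prop-2-en-1-yl]-4,4,5,5-tetramethyl-1,3,2-dioxaborolane | COc1cc(/C=C/CB2OC(C)(C)C(C)(C)O2)cc(OC)c1 | intermediate
20 | (1R,2S)-2-(3,5-dimethoxyphenyl)-1-(4-methoxyphenyl)but-3-en-1-ol | C=C[C@@H](c1cc(OC)cc(OC)c1)[C@H](c1ccc(OC)cc1)O | intermediate
21 | trichloroethylene | ClC=C(Cl)Cl | starting material
22 | 1-[(1R,2S)-1-{[(E)-1,2-dichloroethenyl]oxy}-2-(3,5-dimethoxyphenyl)but-3-en-1-yl]-4-methoxybenzene | C=C[C@@H](c1cc(OC)cc(OC)c1)[C@H](c1ccc(OC)cc1)O/C(Cl)=C\Cl | intermediate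
23 | 9-[(3S,4R)-4-{[(E)-1,2-dichloroethenyl]oxy}-3-(3,5-dimethoxyphenyl)-4-(4-methoxyphenyl)butyl]-9-borabicyclo[3.3.1]nonane | B1(C2CCCC1CCC2)CC[C@@H](c1cc(OC)cc(OC)c1)[C@H](c1ccc(OC)cc1)O/C(Cl)=C\Cl | intermediate (not isolated)
24 | (3S,4R)-4-{[(E)-1,2-dichloroethenyl]oxy}-3-(3,5-dimethoxyphenyl)-4-(4-methoxyphenyl)butan-1-ol | OCC[C@@H](c1cc(OC)cc(OC)c1)[C@H](c1ccc(OC)cc1)O/C(Cl)=C\Cl | intermediate
25 | (3S,4R)-4-{[(E)-1,2-dichloroethenyl]oxy}-3-(3,5-dimethoxyphenyl)-4-(4-methoxyphenyl)butanal | O=CC[C@@H](c1cc(OC)cc(OC)c1)[C@H](c1ccc(OC)cc1)O/C(Cl)=C\Cl | intermediate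
26 | coupling product: the alkenyl carbon of 16 bonded to the carbinol carbon formed from the aldehyde of 25 (CH2=C–CH(OH)–CH2 unit, both carbinol epimers; C-a S, C-b R, C-c S, C-d S, C-e R) | COc1ccc([C@@H](O[Si](C)(C)C(C)(C)C)[C@@H](c2cc(OC)cc(OC)c2[C@H](c2ccc(OC)cc2OC)CC(=C)C(O)C[C@@H](c2cc(OC)cc(OC)c2)[C@H](c2ccc(OC)cc2)O/C(Cl)=C\Cl)C=C)cc1 | intermediate
27 | (3S,4R)-1-BA-4-{[(E)-1,2-dichloroethenyl]oxy}-3-(3,5-dimethoxyphenyl)-4-(4-methoxyphenyl)butan-1-ol (both C-1 epimers) | COc1ccc([C@@H](O[Si](C)(C)C(C)(C)C)[C@@H]2C=C(C(O)C[C@@H](c3cc(OC)cc(OC)c3)[C@H](c3ccc(OC)cc3)O/C(Cl)=C\Cl)C[C@@H](c3ccc(OC)cc3OC)c3c(OC)cc(OC)cc32)cc1 | intermediate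
28 | dilithium salt of 29 (lithium alkoxide at C-1, lithium acetylide at the ethynyl ether) | [Li+].[Li+].COc1ccc([C@@H](O[Si](C)(C)C(C)(C)C)[C@@H]2C=C(C([O-])C[C@@H](c3cc(OC)cc(OC)c3)[C@H](c3ccc(OC)cc3)OC#[C-])C[C@@H](c3ccc(OC)cc3OC)c3c(OC)cc(OC)cc32)cc1 | intermediate (not isolated)
29 | (3S,4R)-1-BA-3-(3,5-dimethoxyphenyl)-4-(ethynyloxy)-4-(4-methoxyphenyl)butan-1-ol (both C-1 epimers) | COc1ccc([C@@H](O[Si](C)(C)C(C)(C)C)[C@@H]2C=C(C(O)C[C@@H](c3cc(OC)cc(OC)c3)[C@H](c3ccc(OC)cc3)OC#C)C[C@@H](c3ccc(OC)cc3OC)c3c(OC)cc(OC)cc32)cc1 | intermediate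
30 | (3S,4R)-1-BA-3-(3,5-dimethoxyphenyl)-4-(ethynyloxy)-4-(4-methoxyphenyl)butan-1-one | COc1ccc([C@@H](O[Si](C)(C)C(C)(C)C)[C@@H]2C=C(C(=O)C[C@@H](c3cc(OC)cc(OC)c3)[C@H](c3ccc(OC)cc3)OC#C)C[C@@H](c3ccc(OC)cc3OC)c3c(OC)cc(OC)cc32)cc1 | intermediate
31 | (3S,4R)-1-BA-3-(3,5-dimethoxyphenyl)-4-(ethynyloxy)-4-(4-methoxyphenyl)-2-(trifluoroacetyl)butan-1-one (both C-2 epimers) | COc1ccc([C@@H](O[Si](C)(C)C(C)(C)C)[C@@H]2C=C(C(=O)C(C(=O)C(F)(F)F)[C@@H](c3cc(OC)cc(OC)c3)[C@H](c3ccc(OC)cc3)OC#C)C[C@@H](c3ccc(OC)cc3OC)c3c(OC)cc(OC)cc32)cc1 | intermediate (not isolated)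
32 | (3R,4R)-1-BA-2-diazo-3-(3,5-dimethoxyphenyl)-4-(ethynyloxy)-4-(4-methoxyphenyl)butan-1-one | COc1ccc([C@@H](O[Si](C)(C)C(C)(C)C)[C@@H]2C=C(C(=O)C(=[N+]=[N-])[C@@H](c3cc(OC)cc(OC)c3)[C@H](c3ccc(OC)cc3)OC#C)C[C@@H](c3ccc(OC)cc3OC)c3c(OC)cc(OC)cc32)cc1 | intermediate
33 | (3R,4R)-2-BA-3-(3,5-dimethoxyphenyl)-4-(ethynyloxy)-4-(4-methoxyphenyl)but-1-en-1-one | COc1ccc([C@@H](O[Si](C)(C)C(C)(C)C)[C@@H]2C=C(C(=C=O)[C@@H](c3cc(OC)cc(OC)c3)[C@H](c3ccc(OC)cc3)OC#C)C[C@@H](c3ccc(OC)cc3OC)c3c(OC)cc(OC)cc32)cc1 | intermediate (not isolated)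
34 | (3R,4R)-5-BA-4-(3,5-dimethoxyphenyl)-3-(4-methoxyphenyl)-2-oxabicyclo[3.2.0]hept-1(7)-en-6-one (C-5 not defined) | COc1ccc([C@@H](O[Si](C)(C)C(C)(C)C)[C@@H]2C=C(C45C(=O)C=C4O[C@@H](c3ccc(OC)cc3)[C@@H]5c3cc(OC)cc(OC)c3)C[C@@H](c3ccc(OC)cc3OC)c3c(OC)cc(OC)cc32)cc1 | intermediate (not isolated)
35 | 2-[(4R,5R)-3-BA-4-(3,5-dimethoxyphenyl)-5-(4-methoxyphenyl)-4,5-dihydrofuran-2-yl]ethen-1-one | COc1ccc([C@@H](O[Si](C)(C)C(C)(C)C)[C@@H]2C=C(C4=C(C=C=O)O[C@@H](c3ccc(OC)cc3)[C@@H]4c3cc(OC)cc(OC)c3)C[C@@H](c3ccc(OC)cc3OC)c3c(OC)cc(OC)cc32)cc1 | intermediate (not isolated)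
36 | keto tautomer of 37 (cyclohexa-2,4-dienone: C=O at C-1A, double bonds C-2A=C-3A and C-4A=C-5A, C-6A an sp3 CH of undefined configuration) | COc1ccc([C@@H](O[Si](C)(C)C(C)(C)C)[C@H]2c3cc(OC)cc(OC)c3[C@H](c3ccc(OC)cc3OC)CC3=C4[C@@H](c5cc(OC)cc(OC)c5)[C@H](c5ccc(OC)cc5)OC4=CC(=O)C32)cc1 | intermediate (not isolated)
37 | ring A phenol: free OH on C-1A, H on C-2A, C-d/C-e dihydrobenzofuran closed on C-3A/C-4A, seven-membered ring on C-5A/C-6A, (S)-CH(OTBS)(4-methoxyphenyl) on C-b; C-a S, C-b S, C-c S, C-d R, C-e R | COc1ccc([C@@H](O[Si](C)(C)C(C)(C)C)[C@H]2c3cc(OC)cc(OC)c3[C@H](c3ccc(OC)cc3OC)Cc3c2c(O)cc2c3[C@@H](c3cc(OC)cc(OC)c3)[C@H](c3ccc(OC)cc3)O2)cc1 | intermediate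
38 | desilylated 37: free secondary alcohol on C-a (S) and free phenol on C-1A | COc1ccc([C@@H](O)[C@H]2c3cc(OC)cc(OC)c3[C@H](c3ccc(OC)cc3OC)Cc3c2c(O)cc2c3[C@@H](c3cc(OC)cc(OC)c3)[C@H](c3ccc(OC)cc3)O2)cc1 | intermediate
39 | octamethyl ether of the target (both trans-dihydrobenzofurans closed; C-a S, C-b S, C-c S, C-d R, C-e R) | COc1ccc([C@H]2Oc3cc4c(c5c3[C@@H]2c2cc(OC)cc(OC)c2[C@H](c2ccc(OC)cc2OC)C5)[C@@H](c2cc(OC)cc(OC)c2)[C@H](c2ccc(OC)cc2)O4)cc1 | intermediate
40 | CNP0154047.3 (octaphenol; C-a S, C-b S, C-c S, C-d R, C-e R) | Oc1ccc([C@H]2Oc3cc4c(c5c3[C@@H]2c2cc(O)cc(O)c2[C@H](c2ccc(O)cc2O)C5)[C@@H](c2cc(O)cc(O)c2)[C@H](c2ccc(O)cc2)O4)cc1 | target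

**Totals**

Total step count: 24 (left fragment 9, right fragment 6, union to target 9).
Longest linear sequence: 18 steps (steps 1–9 and 16–24).

**Steps most likely to fail**

1. Step 21. The diazo group may add as a 1,3-dipole across the tethered electron-rich alkyne before light is absorbed. The carbene may undergo a 1,2-hydrogen shift from C-d instead of the Wolff rearrangement. After the rearrangement the ketene may dimerise or fail to reach the strained bicyclic cyclobutenone. The fallback sets out from 30 and returns at 39, and uses the known intermolecular benzannulation. The ynol ether of 30 is hydrated (pyridinium p-toluenesulfonate, wet THF) to the C-e acetate F1. LiN(SiMe3)2 and CF3CO2CH2CF3 give the trifluoroacetyl diketone F2, and MsN3/Et3N converts it into the diazo ketone F3. Irradiation of F3 (365 nm, ClCH2CH2Cl) with tert-butoxyethyne in excess, removal of the excess alkyne under vacuum and heating to 80 °C is the photochemical Danheiser benzannulation between separate partners and should give the ring A phenol F4, which carries a tert-butyl ether on C-3A. CF3CO2H in CH2Cl2 then removes the tert-butyl group and ionises both p-methoxybenzylic C–O bonds (acetate at C-e, silyl ether at C-a), and the phenols on C-3A and C-1A close the two dihydrobenzofurans under thermodynamic trans control to give 39.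

2. Step 3. Insertion of the doubly ortho-substituted cinnamoyl acceptor into the aryl–rhodium bond may be so slow that protodeboronation of 6 outruns addition, and facial selectivity may erode at the temperature needed. The fallback sets out from 3 and returns at 7, and replaces catalyst control by auxiliary control. Horner–Wadsworth–Emmons reaction of 3 with diethyl {2-oxo-2-[(4R)-2-oxo-4-phenyl-1,3-oxazolidin-3-yl]ethyl}phosphonate (LiCl, i-Pr2NEt, MeCN) gives the N-enoyl oxazolidinone F5. 2,4-Dimethoxyphenylmagnesium bromide with CuBr·SMe2 (THF, −40 °C) adds anti to the 4-phenyl group of the chelated s-cis imide to give the adduct F6 with C-c S. Me(MeO)NH·HCl and AlMe3 in CH2Cl2 convert the imide into 7 and free the auxiliary.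

3. Step 17. Ruthenium hydride species may isomerise the allylic alcohol to a saturated ketone, and slow initiation at the hindered vinyl group on C-b may lead to oligomers instead of ring closure. The fallback sets out from 16 and returns at 27, and closes the ring before the fragments are joined. Miyaura borylation of 16 (PdCl2(PPh3)2, PPh3, KOPh, B2pin2, toluene, 50 °C) gives the 2-boryl diene F7. Ring-closing metathesis (second-generation Grubbs catalyst, CH2Cl2, 40 °C), a well-established closure for 1-substituted vinylboronates, gives the cyclic alkenylboronate F8. NaOH and I2 (THF/H2O, 0 °C) convert it into the alkenyl iodide F9, and CrCl2/NiCl2 coupling of F9 with aldehyde 25 in DMF gives 27 directly.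

**Further compounds**

F1 | step 21 | (1R,2S)-4-BA-2-(3,5-dimethoxyphenyl)-1-(4-methoxyphenyl)-4-oxobutyl acetate (C-e acetate of enone 30 in place of the ethynyl ether) | COc1ccc([C@@H](O[Si](C)(C)C(C)(C)C)[C@@H]2C=C(C(=O)C[C@@H](c3cc(OC)cc(OC)c3)[C@H](c3ccc(OC)cc3)OC(C)=O)C[C@@H](c3ccc(OC)cc3OC)c3c(OC)cc(OC)cc32)cc1
F2 | step 21 | 2-trifluoroacetyl derivative of F1 (at C-4A, both epimers) | COc1ccc([C@@H](O[Si](C)(C)C(C)(C)C)[C@@H]2C=C(C(=O)C(C(=O)C(F)(F)F)[C@@H](c3cc(OC)cc(OC)c3)[C@H](c3ccc(OC)cc3)OC(C)=O)C[C@@H](c3ccc(OC)cc3OC)c3c(OC)cc(OC)cc32)cc1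
F3 | step 21 | α-diazo ketone with C-e acetate (diazo on C-4A) | COc1ccc([C@@H](O[Si](C)(C)C(C)(C)C)[C@@H]2C=C(C(=O)C(=[N+]=[N-])[C@@H](c3cc(OC)cc(OC)c3)[C@H](c3ccc(OC)cc3)OC(C)=O)C[C@@H](c3ccc(OC)cc3OC)c3c(OC)cc(OC)cc32)cc1
F4 | step 21 | ring A phenol with free OH on C-1A, tert-butoxy on C-3A, open-chain C-d/C-e arm with C-e acetate, TBS ether on C-a | COc1ccc([C@@H](O[Si](C)(C)C(C)(C)C)[C@H]2c3cc(OC)cc(OC)c3[C@H](c3ccc(OC)cc3OC)Cc3c2c(O)cc(OC(C)(C)C)c3[C@@H](c3cc(OC)cc(OC)c3)[C@H](c3ccc(OC)cc3)OC(C)=O)cc1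
F5 | step 3 | (4R)-3-[(2E)-3-(2-bromo-4,6-dimethoxyphenyl)prop-2-enoyl]-4-phenyl-1,3-oxazolidin-2-one | O=C(/C=C/c1c(Br)cc(OC)cc1OC)N1C(=O)OC[C@H]1c1ccccc1
F6 | step 3 | (4R)-3-[(3S)-3-(2-bromo-4,6-dimethoxyphenyl)-3-(2,4-dimethoxyphenyl)propanoyl]-4-phenyl-1,3-oxazolidin-2-one | O=C(C[C@@H](c1ccc(OC)cc1OC)c1c(OC)cc(OC)cc1Br)N1C(=O)OC[C@H]1c1ccccc1
F7 | step 17 | 2-boryl diene: 16 with Bpin in place of the triflate | COc1ccc([C@@H](O[Si](C)(C)C(C)(C)C)[C@@H](c2cc(OC)cc(OC)c2[C@H](c2ccc(OC)cc2OC)CC(=C)B2OC(C)(C)C(C)(C)O2)C=C)cc1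
F8 | step 17 | 2-BA-4,4,5,5-tetramethyl-1,3,2-dioxaborolane | COc1ccc([C@@H](O[Si](C)(C)C(C)(C)C)[C@@H]2C=C(B3OC(C)(C)C(C)(C)O3)C[C@@H](c3ccc(OC)cc3OC)c3c(OC)cc(OC)cc32)cc1
F9 | step 17 | BA iodide (iodine on C-5A) | COc1ccc([C@@H](O[Si](C)(C)C(C)(C)C)[C@@H]2C=C(I)C[C@@H](c3ccc(OC)cc3OC)c3c(OC)cc(OC)cc32)cc1
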